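## Structural features

The target 15 is a flavanone: a benzene ring (ring A) fused through C4a and C8a to a dihydropyranone (ring C: O1, C2, C3, C4=O), with a 3,4-dimethoxyphenyl group (ring B) on C2. Ring A carries no hydrogen: C4a holds the acyl carbon C4, C5, C6 and C7 hold methoxy groups, C8 a free hydroxyl and C8a the ring oxygen O1. C2 is the only stereocentre (S) and has no stereogenic neighbour. It is benzylic, bound to O1 and β to the C4 ketone, so acid or base can open ring C by a retro-oxa-Michael reaction to the 2'-hydroxychalcone and reclose it without facial control. Other weak points are the C8 hydroxyl para to the C5 methoxy group (a hydroquinone monoether, easily oxidised to a quinone), the C5 methyl ether peri to the carbonyl (the one most readily cleaved by Lewis acids) and the electron-rich ring B, which competes for electrophiles. The real difficulty is the ordered placement of six different substituents on ring A, with one unprotected hydroxyl among three methyl ethers, while ring C is closed under conditions that never let C2 epimerise. The key step uses the fact that C8a (bonded to O1) and C4a (bonded to C4) are adjacent carbons of ring A. They can be the two carbons of an aryne that takes up the oxygen and the acyl carbon of a chiral β-hydroxy ester in one operation. The C5 methoxy group and a silyl placeholder at C8 flank that aryne and steer the addition.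

## Logic of the disconnections

15 to 13 (through 14): the C8–O bond is cut and replaced first by C8–B, then by C8–I. The free phenol para to a methoxy group is the most oxidation-prone function, so it is made last. This reduces the phenol problem to an aryl halide. The forward steps must borylate a carbon with two ortho substituents and oxidise the boronate without a base strong enough to open ring C.

13 to 12: the C8–I bond is traced back to a C8–Si bond. Silicon is needed at C8 for the ring-forming step, and an aryl–silicon bond on an electron-rich ring can be exchanged ipso for iodine. Nothing is gained in skeleton, but the C8 substituent becomes the group that controls the key step. The electrophile must choose C8 over the free positions of ring B.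

12 to 7 and 11: the bonds O1–C8a and C4–C4a are cut. They end on adjacent ring-A carbons, so cutting both removes ring C and divides the molecule into two pieces of similar size. C2 goes into 11 with its C–O bond intact, so no stereocentre has to be made on the assembled skeleton. The forward step needs the aryne from 7 to accept oxygen at the silicon-flanked carbon, the resulting aryl anion to acylate faster than it is protonated, and conditions that leave C2 untouched.

7 to 4 to 2 to 1: the O–S bond, the two C–Si bonds and the two C–Br bonds are cut in turn (3, 5 and 6 are the in-flask stages). The two positions ortho to the hydroxyl of 1 are equivalent and are the only free ring carbons, so none of these steps involves a regiochemical decision. The forward steps need a bromine–lithium exchange followed by an oxygen-to-carbon silyl shift, twice, and then sulfonylation of a phenolate flanked by two silyl groups.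

11 to 10 to 8 and 9: the C–H bond at the carbinol carbon is cut (hydride to a ketone), then the bond between the ketone α-carbon and the ester carbon (Claisen disconnection). This reaches two cheap achiral materials. The forward reduction must be enantioselective in the (S) sense.

## Other disconnections considered

Alternative 1: The cut is O1–C8a alone, on a flavan-4-ol whose C4 oxygen is silylated. In the forward key step zerovalent palladium would insert into the C8a–Br bond of the bromo alcohol A2, the (S)-benzylic alkoxide would bind to palladium, and C–O reductive elimination would close ring C to give A1.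
- In its favour:
  - The C2–O bond is not touched, so configuration is retained. On stereochemistry this is the equal of the chosen plan.
  - The position of bromine fixes the regiochemistry on ring A without reliance on aryne polarisation. This is better than the chosen plan.
  - Intramolecular palladium-catalysed aryl etherification to chromans is an established reaction type, whereas the chosen key step is not. This is also a point for the alternative.
- Against it here:
  - The C–Br bond of A2 lies between a benzyloxy group and the side chain on an electron-rich ring, so oxidative addition should be slow.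
  - A secondary benzylic alkoxide on palladium can undergo β-hydride elimination, which reduces the arene and oxidises the carbinol.
  - The strong base rules out a C4 ketone (retro-aldol and chalcone formation). C4 must travel as a protected alcohol, so A1 is a mixture of epimers of no value.
  - Desilylation, oxidation at C4 and hydrogenolysis of the benzyl ether still follow the key step.
- Comparison: A2 needs a ring A with bromine, benzyloxy and three methoxy groups all differentiated, plus a chiral 1,3-diol chain. The key step forms one bond against two in the chosen plan. The route would be about thirteen steps against eight, so it is worse on step economy.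

Alternative 2: The cuts are O1–C2 and C3–C4. In the forward key step a chiral phosphoric acid would dehydrate the hydroxybenzyl alcohol A4 to its ortho-quinone methide, which would add the styrene A5 in a hetero-Diels–Alder reaction to give the flavan A3, with C2 set by the catalyst.
- In its favour:
  - Two bonds, ring C and the stereocentre arise in one catalytic step from an achiral alkene. This is better than the chosen plan, which needs a separate asymmetric hydrogenation.
  - Convergence is equal.
  - The regiochemistry follows from polarity (nucleophilic terminal carbon of A5 to the methide carbon).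
- Against it here:
  - A3 has a CH2 group at C4, so the carbonyl must be introduced afterwards by benzylic oxidation. The C2–H bond of A3 is benzylic and α to oxygen, hence more activated than C4–H, and A3 also holds a benzyl ether and two electron-rich rings. Wrong-site oxidation, over-oxidation to the flavone and degradation of ring A are all plausible.
  - Enantiocontrol in this reaction type is best established for quinone methides with an aryl group on the methide carbon. A4 gives an unsubstituted one, and A5 is prone to acid-induced oligomerisation.
- Comparison: both plans close ring C by a polar two-bond annulation, but the chosen plan delivers C4 directly at the ketone level. About ten steps would be needed, comparable to or slightly worse than the chosen plan, with the risk moved to a late oxidation.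

Alternative 3: The cut is C8–C8a, and with it ring A is taken back to a four-membered ring. In the forward key step the cyclobutenone A7 would open on heating (4π) to a dienylketene. A 6π closure that joins the ketene carbon to C8a, then tautomerisation, would give A6. A7 would be made by adding a 5-metallated dihydropyran to the squaric ester A8 and O-methylating the adduct.
- In its favour:
  - All oxygens of ring A come from A8 and the methylation, so the C8 hydroxyl appears free and in the right place with no silicon-to-oxygen exchange. This is better than the chosen plan.
  - There is no regiochemical question on ring A. This is better than the chosen plan.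
  - The conditions are neutral and thermal, so C2 is safe. This is equal or better.
  - The ring expansion is a well-established reaction type. It is better on precedent.
- Against it here:
  - The difficulty moves to the dihydropyran fragment. It must carry C2 (S), a protected C4 carbinol that only stands in for the ketone and is later destroyed, and a metal at the carbon that becomes C4a.
  - A6 is an air-sensitive hydroquinone monoether.
  - After the key step the silyl ether must be removed and C4 oxidised next to the unprotected C8 phenol, which probably forces an extra protection and deprotection.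
- Comparison: this is the only plan that builds ring A instead of decorating it, and its key step is the safest mechanistically. At about fourteen steps it is the longest of the four.

Key step: step 6

Remark: flavanone numbering (O1, C2, C3, C4, C4a, C5 to C8, C8a; ring A = fused benzene ring, ring B = 3,4-dimethoxyphenyl group, ring C = pyranone ring) is also used for the precursor atoms that become these positions; (R)-BINAP is assumed to give the (S)-carbinol 11, with the same facial sense that gives (R)-3-hydroxybutanoates (the descriptor changes only because aryl outranks CH2CO2Me).

## Route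

Step 1
Reactants: 1 3,4,5-trimethoxyphenol
Product: 2 2,6-dibromo-3,4,5-trimethoxyphenol
Conditions: NBS (2.1 equiv), MeCN, −20 °C to 0 °C, dark
Reagents that add atoms: N-bromosuccinimide, O=C1CCC(=O)N1Br
Why: Electrophilic aromatic bromination; the two carbons ortho to the hydroxyl are the only unsubstituted ring positions and are equivalent, and NBS at low temperature delivers bromine without the excess oxidant that could take this electron-rich phenol to a quinone.

Step 2
Reactants: 2 2,6-dibromo-3,4,5-trimethoxyphenol
Product: 4 2-bromo-3,4,5-trimethoxy-6-(trimethylsilyl)phenol, via dibromoaryl trimethylsilyl ether 3 (not isolated)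
Conditions: HMDS, THF, reflux, then evaporation; n-BuLi (1.05 equiv), THF, −78 °C to rt; aq. NH4Cl
Reagents that add atoms: hexamethyldisilazane, C[Si](C)(C)N[Si](C)(C)C
Why: O-silylation, then bromine–lithium exchange gives an aryllithium ortho to the silyl ether, which undergoes the anionic 1,3-shift of silicon from oxygen to carbon (retro-Brook rearrangement). One equivalent of n-BuLi exchanges only one of the two equivalent bromines, because the lithium phenolate formed is deactivated toward further exchange at low temperature.

Step 3
Reactants: 4 2-bromo-3,4,5-trimethoxy-6-(trimethylsilyl)phenol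
Product: 7 3,4,5-trimethoxy-2,6-bis(trimethylsilyl)phenyl trifluoromethanesulfonate, via bromo(silyl)aryl trimethylsilyl ether 5 (not isolated), via lithium bis(trimethylsilyl)phenolate 6 (not isolated)
Conditions: HMDS, THF, reflux, then evaporation; n-BuLi (1.05 equiv), THF, −78 °C to rt; Tf2O (1.2 equiv), −78 °C to 0 °C
Reagents that add atoms: hexamethyldisilazane, C[Si](C)(C)N[Si](C)(C)C; trifluoromethanesulfonic anhydride, FC(F)(F)S(=O)(=O)OS(=O)(=O)C(F)(F)F
Why: The same O-silylation, bromine–lithium exchange and retro-Brook sequence at the remaining bromine gives phenolate 6, which is sulfonylated in the same flask; this is the standard one-pot preparation of ortho-silylaryl triflates from ortho-bromophenols.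

Step 4
Reactants: 8 3,4-dimethoxyacetophenone; 9 dimethyl carbonate
Product: 10 methyl 3-(3,4-dimethoxyphenyl)-3-oxopropanoate
Conditions: NaH (2.5 equiv), dimethyl carbonate (3 equiv), toluene, 80 °C; AcOH, H2O
Reagents that add atoms: none
Why: Crossed Claisen condensation of the ketone enolate with a carbonate that cannot enolise; it is driven to completion by deprotonation of the β-keto ester, hence the second equivalent of base.

Step 5
Reactants: 10 methyl 3-(3,4-dimethoxyphenyl)-3-oxopropanoate
Product: 11 methyl (3S)-3-(3,4-dimethoxyphenyl)-3-hydroxypropanoate
Conditions: H2 (20 bar), [RuCl(p-cymene)((R)-BINAP)]Cl (0.5 mol %), MeOH, 60 °C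
Reagents that add atoms: none
Why: Noyori asymmetric hydrogenation of a β-keto ester; chelation of the ketone and ester carbonyls to the BINAP–ruthenium hydride fixes the face of hydride delivery, and with (R)-BINAP the carbinol should be (S). Methanol matches the methyl ester, so transesterification is of no consequence.

Step 6
Reactants: 7 3,4,5-trimethoxy-2,6-bis(trimethylsilyl)phenyl trifluoromethanesulfonate; 11 methyl (3S)-3-(3,4-dimethoxyphenyl)-3-hydroxypropanoate
Product: 12 (2S)-2-(3,4-dimethoxyphenyl)-5,6,7-trimethoxy-8-(trimethylsilyl)chroman-4-one
Conditions: 11 (1.0 equiv), 7 (1.5 equiv, added over 4 h), CsF (4 equiv), THF, 60 °C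
Reagents that add atoms: none
Why: Proposed new method: fluoride attacks one of the two equivalent trimethylsilyl groups of 7 and triflate leaves, giving an aryne flanked by the future C5 methoxy group on one side and the remaining silyl group on the other; the caesium alkoxide of 11 adds to the silicon-flanked carbon (C8a), the aryl anion formed at C4a attacks the ester carbonyl, and loss of methoxide gives the ketone, the closest known reaction types being the fluoride-mediated annulation of arynes with methyl salicylates to xanthones (oxygen addition, then intramolecular acylation) and nucleophilic additions to 3-silyl- and 3-methoxyarynes. Ring C closes by a 6-exo-trig acyl substitution of the C4a carbanion on C4. No stereocentre is created: C2 comes from 11 and its C–O bond is never broken, so the (S) configuration is carried over. The regioselectivity needed is oxygen at C8a and not at C4a; the inductively withdrawing methoxy group stabilises negative charge on the adjacent carbon and the electropositive silyl group makes its neighbouring aryne carbon the more electrophilic end, so both substituents act in the same direction and only the bulk of silicon opposes them. The chemoselectivity needed is acylation of the aryl anion before protonation; an aprotic solvent, slow release of the aryne and the six-membered transition state favour it. The surplus of 7 consumes the liberated methoxide, which limits base-induced opening of ring C in 12.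

Step 7
Reactants: 12 (2S)-2-(3,4-dimethoxyphenyl)-5,6,7-trimethoxy-8-(trimethylsilyl)chroman-4-one
Product: 13 (2S)-2-(3,4-dimethoxyphenyl)-8-iodo-5,6,7-trimethoxychroman-4-one
Conditions: ICl (1.05 equiv), CH2Cl2, −78 °C to −20 °C; aq. Na2S2O3
Reagents that add atoms: iodine monochloride, ClI
Why: Electrophilic ipso-iododesilylation: the iodine cation attacks C8, the arenium ion is stabilised by the β-silicon, and chloride removes silicon. C8 is the most nucleophilic aromatic carbon (ortho to O1 and to the C7 methoxy group, para to the C5 methoxy group, activated by silicon), and one equivalent at low temperature should leave ring B and C2 untouched.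

Step 8
Reactants: 13 (2S)-2-(3,4-dimethoxyphenyl)-8-iodo-5,6,7-trimethoxychroman-4-one
Product: 15 (2S)-2-(3,4-dimethoxyphenyl)-8-hydroxy-5,6,7-trimethoxychroman-4-one, via C8 pinacol boronate 14 (not isolated)
Conditions: B2pin2 (1.5 equiv), Pd(OAc)2 (5 mol %), SPhos (10 mol %), KOAc (3 equiv), 1,4-dioxane, 80 °C; filtration through silica; then 30% H2O2, NaHCO3, THF/H2O, 0 °C; aq. Na2S2O3
Reagents that add atoms: bis(pinacolato)diboron, CC1(C)OB(OC1(C)C)B1OC(C)(C)C(C)(C)O1 (boryl group of 14); hydrogen peroxide, OO (oxygen at C8 of 15)
Why: Miyaura borylation (oxidative addition of zerovalent palladium to the C8–I bond, acetate-assisted transmetalation, reductive elimination), then oxidation of the C–B bond by hydroperoxide with 1,2-shift of the aryl group from boron to oxygen. KOAc and NaHCO3 are weak bases chosen to keep ring C closed so that C2 stays (S), and the bulky electron-rich phosphine is meant to cope with the two ortho substituents.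

## Compound list

1 | 3,4,5-trimethoxyphenol | COc1cc(O)cc(OC)c1OC | starting material
2 | 2,6-dibromo-3,4,5-trimethoxyphenol | COc1c(Br)c(O)c(Br)c(OC)c1OC | intermediate
3 | (2,6-dibromo-3,4,5-trimethoxyphenoxy)trimethylsilane | COc1c(Br)c(O[Si](C)(C)C)c(Br)c(OC)c1OC | intermediate
4 | 2-bromo-3,4,5-trimethoxy-6-(trimethylsilyl)phenol | COc1c(Br)c(O)c([Si](C)(C)C)c(OC)c1OC | intermediate
5 | [2-bromo-3,4,5-trimethoxy-6-(trimethylsilyl)phenoxy]trimethylsilane | COc1c(Br)c(O[Si](C)(C)C)c([Si](C)(C)C)c(OC)c1OC | intermediate
6 | lithium 3,4,5-trimethoxy-2,6-bis(trimethylsilyl)phenolate | [Li+].[O-]c1c([Si](C)(C)C)c(OC)c(OC)c(OC)c1[Si](C)(C)C | intermediate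
7 | 3,4,5-trimethoxy-2,6-bis(trimethylsilyl)phenyl trifluoromethanesulfonate | C[Si](C)(C)c1c(OC)c(OC)c(OC)c([Si](C)(C)C)c1OS(=O)(=O)C(F)(F)F | intermediate
8 | 3,4-dimethoxyacetophenone | CC(=O)c1ccc(OC)c(OC)c1 | starting material
9 | dimethyl carbonate | COC(=O)OC | starting material
10 | methyl 3-(3,4-dimethoxyphenyl)-3-oxopropanoate | COC(=O)CC(=O)c1ccc(OC)c(OC)c1 | intermediate
11 | methyl (3S)-3-(3,4-dimethoxyphenyl)-3-hydroxypropanoate | COc1ccc([C@@H](O)CC(=O)OC)cc1OC | intermediate
12 | (2S)-2-(3,4-dimethoxyphenyl)-5,6,7-trimethoxy-8-(trimethylsilyl)chroman-4-one | COc1ccc([C@@H]2CC(=O)c3c(c([Si](C)(C)C)c(OC)c(OC)c3OC)O2)cc1OC | intermediate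
13 | (2S)-2-(3,4-dimethoxyphenyl)-8-iodo-5,6,7-trimethoxychroman-4-one | COc1ccc([C@@H]2CC(=O)c3c(c(I)c(OC)c(OC)c3OC)O2)cc1OC | intermediate
14 | (2S)-2-(3,4-dimethoxyphenyl)-5,6,7-trimethoxy-8-(4,4,5,5-tetramethyl-1,3,2-dioxaborolan-2-yl)chroman-4-one | COc1ccc([C@@H]2CC(=O)c3c(c(B4OC(C)(C)C(C)(C)O4)c(OC)c(OC)c3OC)O2)cc1OC | intermediate
15 | (2S)-2-(3,4-dimethoxyphenyl)-8-hydroxy-5,6,7-trimethoxychroman-4-one | COc1ccc([C@@H]2CC(=O)c3c(c(O)c(OC)c(OC)c3OC)O2)cc1OC | target

## Step count and least certain steps

Total step count: 8. Longest linear sequence: 6 (steps 1, 2, 3, 6, 7, 8); the second branch (steps 4 and 5) joins at step 6.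

**Step 6 (key step, Proposed new method).**
- Most likely failure: protonation of the C4a aryl anion (by the hydroxyl of unreacted 11 or by the ester α-CH2) before it reaches the ester carbonyl, followed by β-elimination of the new aryloxide from the ester enolate.
- Other possibilities: retro-aldol cleavage of the alkoxide of 11, addition in the reverse orientation under the steric pressure of silicon, and base-induced opening of ring C with erosion at C2.
- Reason: a secondary alkoxide is a weaker aryne nucleophile than the phenolates for which this kind of annulation is established, and 11 has acidic α-hydrogens that salicylates lack.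
- Fallback (known chemistry, no aryne), setting out from 4 and coming back at 12: 4 is converted to its dianion (n-BuLi, 2.2 equiv, THF, −78 °C to 0 °C; O–H deprotonation, then bromine–lithium exchange) and acylated with N-methoxy-N-methylacetamide to give 1-[2-hydroxy-4,5,6-trimethoxy-3-(trimethylsilyl)phenyl]ethan-1-one F1. Condensation with N,N-dimethylformamide dimethyl acetal (neat, 90 °C) should give the enaminone (2E)-3-(dimethylamino)-1-[2-hydroxy-4,5,6-trimethoxy-3-(trimethylsilyl)phenyl]prop-2-en-1-one F2, which closes in warm acetic acid to 5,6,7-trimethoxy-8-(trimethylsilyl)-4H-chromen-4-one F3. Enantioselective conjugate addition of 3,4-dimethoxyphenylboronic acid (Pd(OCOCF3)2, the antipode of the t-BuPyOx ligand that places the aryl group for (2S), NH4PF6, H2O, 1,2-dichloroethane, 60 °C) then forms the C2–aryl bond and returns to 12. Here C2 is set by the catalyst and ring C is closed before the stereocentre exists.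

**Step 8.**
- Most likely failure: slow oxidative addition and transmetalation at the doubly ortho-substituted C8, ending in reductive loss of iodine.
- Other possibilities: acetate-induced opening of ring C at 80 °C with erosion at C2, and over-oxidation of the hydroquinone-type ring A during the peroxide stage.
- Fallback without palladium or hot base, setting out from 13 and coming back at 14: reduction with NaBH4 (MeOH/THF, 0 °C) should give (2S,4S)-2-(3,4-dimethoxyphenyl)-8-iodo-5,6,7-trimethoxychroman-4-ol F4, in which C2 can no longer epimerise. Deprotonation of the alcohol (NaH), iodine–lithium exchange (t-BuLi, 2 equiv, THF, −78 °C) and trapping with 2-isopropoxy-4,4,5,5-tetramethyl-1,3,2-dioxaborolane would give (2S,4S)-2-(3,4-dimethoxyphenyl)-5,6,7-trimethoxy-8-(4,4,5,5-tetramethyl-1,3,2-dioxaborolan-2-yl)chroman-4-ol F5. Oxidation of the carbinol with Dess–Martin periodinane returns to 14, which is oxidised as in the second stage of step 8.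

**Step 7.**
- Most likely failure: competing electrophilic iodination of ring B (para to its 3-methoxy group), or opening of ring C by adventitious acid.
- Fallback with an electrophile that does not substitute aromatic C–H bonds, setting out from 12 and coming back at 14: ipso-borodesilylation with BCl3 (1.1 equiv, CH2Cl2, −78 °C) should give (2S)-8-(dichloroboranyl)-2-(3,4-dimethoxyphenyl)-5,6,7-trimethoxychroman-4-one F6. Treatment with pinacol and NaHCO3 work-up leads to 14. One equivalent and low temperature are needed to spare the C5 methyl ether.

**Step 3.**
- Most likely failure: incomplete O-silylation of the hindered phenol 4 (the free phenol then quenches n-BuLi), or sluggish sulfonylation of the doubly silyl-flanked phenolate 6, with desilylation on work-up.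
- Fallback that builds both C–Si bonds by directed ortho-metalation instead of silyl migration, setting out from 1 and coming back at 7: 1 and isopropyl isocyanate (cat. Et3N) give 3,4,5-trimethoxyphenyl N-isopropylcarbamate F7. In-situ N-silylation (TBSOTf, TMEDA), ortho-lithiation (n-BuLi, TMEDA, −78 °C) and TMSCl give 3,4,5-trimethoxy-2-(trimethylsilyl)phenyl N-isopropylcarbamate F8. A second round at the other ortho position gives 3,4,5-trimethoxy-2,6-bis(trimethylsilyl)phenyl N-isopropylcarbamate F9. Cleavage of the carbamate through the isocyanate (Et2NH, DBU, MeCN, 40 °C) and triflation of the freed phenolate with PhNTf2 in the same flask give 7.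

## Further compounds

F1 | step 6 | 1-[2-hydroxy-4,5,6-trimethoxy-3-(trimethylsilyl)phenyl]ethan-1-one | CC(=O)c1c(O)c([Si](C)(C)C)c(OC)c(OC)c1OC
F2 | step 6 | (2E)-3-(dimethylamino)-1-[2-hydroxy-4,5,6-trimethoxy-3-(trimethylsilyl)phenyl]prop-2-en-1-one | CN(C)/C=C/C(=O)c1c(O)c([Si](C)(C)C)c(OC)c(OC)c1OC
F3 | step 6 | 5,6,7-trimethoxy-8-(trimethylsilyl)-4H-chromen-4-one | O=c1ccoc2c([Si](C)(C)C)c(OC)c(OC)c(OC)c12
F4 | step 8 | (2S,4S)-2-(3,4-dimethoxyphenyl)-8-iodo-5,6,7-trimethoxychroman-4-ol | COc1ccc([C@@H]2C[C@H](O)c3c(c(I)c(OC)c(OC)c3OC)O2)cc1OC
F5 | step 8 | (2S,4S)-2-(3,4-dimethoxyphenyl)-5,6,7-trimethoxy-8-(4,4,5,5-tetramethyl-1,3,2-dioxaborolan-2-yl)chroman-4-ol | COc1ccc([C@@H]2C[C@H](O)c3c(c(B4OC(C)(C)C(C)(C)O4)c(OC)c(OC)c3OC)O2)cc1OC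
F6 | step 7 | (2S)-8-(dichloroboranyl)-2-(3,4-dimethoxyphenyl)-5,6,7-trimethoxychroman-4-one | COc1ccc([C@@H]2CC(=O)c3c(c(B(Cl)Cl)c(OC)c(OC)c3OC)O2)cc1OC
F7 | step 3 | 3,4,5-trimethoxyphenyl N-isopropylcarbamate | CC(C)NC(=O)Oc1cc(OC)c(OC)c(OC)c1
F8 | step 3 | 3,4,5-trimethoxy-2-(trimethylsilyl)phenyl N-isopropylcarbamate | CC(C)NC(=O)Oc1cc(OC)c(OC)c(OC)c1[Si](C)(C)C
F9 | step 3 | 3,4,5-trimethoxy-2,6-bis(trimethylsilyl)phenyl N-isopropylcarbamate | CC(C)NC(=O)Oc1c([Si](C)(C)C)c(OC)c(OC)c(OC)c1[Si](C)(C)C
A1 | alternative 1 | (2S)-8-(benzyloxy)-4-[(tert-butyldimethylsilyl)oxy]-2-(3,4-dimethoxyphenyl)-5,6,7-trimethoxychromane (both C4 epimers) | COc1ccc([C@@H]2CC(O[Si](C)(C)C(C)(C)C)c3c(c(OCc4ccccc4)c(OC)c(OC)c3OC)O2)cc1OC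
A2 | alternative 1 | (1S)-3-[3-(benzyloxy)-2-bromo-4,5,6-trimethoxyphenyl]-3-[(tert-butyldimethylsilyl)oxy]-1-(3,4-dimethoxyphenyl)propan-1-ol (both C3 epimers) | COc1ccc([C@@H](O)CC(O[Si](C)(C)C(C)(C)C)c2c(Br)c(OCc3ccccc3)c(OC)c(OC)c2OC)cc1OC
A3 | alternative 2 | (2S)-8-(benzyloxy)-2-(3,4-dimethoxyphenyl)-5,6,7-trimethoxychromane | COc1ccc([C@@H]2CCc3c(c(OCc4ccccc4)c(OC)c(OC)c3OC)O2)cc1OC
A4 | alternative 2 | 2-(benzyloxy)-6-(hydroxymethyl)-3,4,5-trimethoxyphenol | OCc1c(O)c(OCc2ccccc2)c(OC)c(OC)c1OC
A5 | alternative 2 | 4-ethenyl-1,2-dimethoxybenzene (3,4-dimethoxystyrene) | C=Cc1ccc(OC)c(OC)c1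
A6 | alternative 3 | (2S,4S)-4-[(tert-butyldimethylsilyl)oxy]-2-(3,4-dimethoxyphenyl)-5,6,7-trimethoxychroman-8-ol (2,4-cis) | COc1ccc([C@@H]2C[C@H](O[Si](C)(C)C(C)(C)C)c3c(c(O)c(OC)c(OC)c3OC)O2)cc1OC
A7 | alternative 3 | 4-[(2S,4S)-4-[(tert-butyldimethylsilyl)oxy]-2-(3,4-dimethoxyphenyl)-3,4-dihydro-2H-pyran-5-yl]-2,3,4-trimethoxycyclobut-2-en-1-one (both epimers at the cyclobutenone carbon) | COc1ccc([C@@H]2C[C@H](O[Si](C)(C)C(C)(C)C)C(C3(OC)C(OC)=C(OC)C3=O)=CO2)cc1OC
A8 | alternative 3 | 3,4-dimethoxycyclobut-3-ene-1,2-dione (dimethyl squarate) | COC1=C(OC)C(=O)C1=O
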